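**Retrosynthetic overview**
1. Target 20 ⇐ enal 19 ⇐ 17‑silyloxy‑15‑ol 15: the C17 acid comes from MnO2/Pinnick oxidation of a Δ7 allylic alcohol, the C15 ester from isobutyryl chloride 16.
2. Δ7‑17‑ol 13 ⇐ 8α,17‑epoxide 12 ⇐ exocyclic olefin 11 (methyl copalate): ring B is functionalised by epoxidation and epoxide → allylic alcohol isomerisation.
3. (13E)‑enoate 11 ⇐ (Z)‑enol phosphate 10 + Me2CuLi ⇐ β‑keto ester 8. Key C–C bond (C14–C15): intermolecular crossed Claisen condensation of methyl ketone 5 with dimethyl carbonate 6.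
4. Ketone 5 ⇐ (−)‑sclareol 1 by KMnO4 excision of C14–C15 and exo‑selective dehydration.
5. No ring is formed: rings A and B (trans‑decalin with C5, C9, C10 set) arrive intact from sclareol.

Assumption: labdane numbering is used (C17 on C8, C16 on C13, C20 on C10); every bicyclic compound keeps the sclareol nucleus (trans‑decalin, 5α‑H, 9α‑H with the side chain β, 10β‑CH3), and from compound 7 on the former C16 methyl carbon of sclareol is C14.

**Step 1**
Reactants: 1 (−)‑sclareol, (13R)‑labd‑14‑ene‑8α,13‑diol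
Product: 3 hydroxy ketone ((8α)‑8‑hydroxy‑14,15‑dinorlabdan‑13‑one), via hydroxy acid 2 (not isolated)
Conditions: KMnO4, acetone/H2O, 0 °C → rt
Reagents that add atoms: none
Why: Permanganate oxidative cleavage of the vinyl carbinol, then oxidative decarboxylation of the α‑hydroxy acid, removes C14 and C15 and leaves the methyl ketone without touching C5, C8, C9 or C10.

**Step 2**
Reactants: 3 hydroxy ketone
Product: 5 olefin ketone (14,15‑dinorlabd‑8(17)‑en‑13‑one), via chlorosulfite 4 (not isolated)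
Conditions: SOCl2, pyridine, CH2Cl2, −78 °C
Reagents that add atoms: none
Why: E2 elimination of the equatorial 8α‑chlorosulfite, whose only anti‑periplanar hydrogens are on the axial C17 methyl group, gives the exocyclic olefin.

**Step 3 (key C–C bond)**
Reactants: 5 olefin ketone; 6 dimethyl carbonate
Product: 8 β‑keto ester (methyl 13‑oxo‑16‑norlabd‑8(17)‑en‑15‑oate), via sodium enolate 7 (not isolated)
Conditions: NaH, THF, reflux; cold aq. HCl
Reagents that add atoms: none
Why: Crossed Claisen condensation in which the less hindered methyl enolate of 5 is acylated by the carbonate and the equilibrium is pulled over by the stabilised β‑keto ester enolate 7, which is protonated on the acidic quench.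

**Step 4**
Reactants: 8 β‑keto ester
Product: 10 enol phosphate (methyl (13Z)‑13‑(diethoxyphosphoryloxy)‑16‑norlabda‑8(17),13‑dien‑15‑oate), via lithium enolate 9 (not isolated)
Conditions: LiN(SiMe3)2, Et2O, 0 °C; ClP(O)(OEt)2, 0 °C → rt
Reagents that add atoms: diethyl chlorophosphate, CCOP(=O)(Cl)OCC
Why: Enolate O‑phosphorylation (enol phosphate formation of the Weiler type) of the tight lithium chelate in ether, in which the enolate oxygen is held cis to the ester carbonyl, fixes the Z geometry.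

**Step 5**
Reactants: 10 enol phosphate
Product: 11 methyl copalate (methyl (13E)‑labda‑8(17),13‑dien‑15‑oate)
Conditions: Me2CuLi (from MeLi, CuI), Et2O, −78 → −45 °C; aq. NH4Cl
Reagents that add atoms: lithium dimethylcuprate, [Li+].C[Cu-]C
Why: Cuprate addition–elimination on the β‑phosphoryloxy enoate proceeds with retention, so the new methyl is cis to the ester and the 13E olefin results.

**Step 6**
Reactants: 11 methyl copalate
Product: 12 epoxide (methyl (13E)‑8α,17‑epoxylabd‑13‑en‑15‑oate)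
Conditions: mCPBA, CH2Cl2, 0 °C
Reagents that add atoms: mCPBA, O=C(OO)c1cccc(Cl)c1
Why: Prilezhaev epoxidation picks the electron‑rich exocyclic olefin over the conjugated enoate and attacks from the α face, away from the axial C10 methyl; the C8 epimer would converge in step 7.

**Step 7**
Reactants: 12 epoxide
Product: 13 allylic alcohol (methyl (13E)‑17‑hydroxylabda‑7,13‑dien‑15‑oate)
Conditions: Al(OiPr)3, toluene, reflux; aqueous work‑up
Reagents that add atoms: none
Why: Aluminium‑alkoxide‑mediated epoxide → allylic alcohol isomerisation (syn β‑elimination through a cyclic transition state) removes the accessible C7 hydrogen, not the hindered C9 hydrogen, so the Δ7 primary allylic alcohol forms and C9 is untouched.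

**Step 8**
Reactants: 13 allylic alcohol
Product: 14 silyl ether (methyl (13E)‑17‑(tert‑butyldimethylsilyloxy)labda‑7,13‑dien‑15‑oate)
Conditions: TBSCl, imidazole, DMF, rt
Reagents that add atoms: tert‑butyldimethylsilyl chloride, CC(C)(C)[Si](C)(C)Cl
Why: Standard silylation of a primary alcohol, which keeps the C17 oxygen apart from the C15 oxygen to come.

**Step 9**
Reactants: 14 silyl ether
Product: 15 C15 alcohol ((13E)‑17‑(tert‑butyldimethylsilyloxy)labda‑7,13‑dien‑15‑ol)
Conditions: i‑Bu2AlH, CH2Cl2, −78 °C; aq. potassium sodium tartrate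
Reagents that add atoms: none
Why: 1,2‑Reduction of the enoate by the aluminium hydride gives the allylic alcohol with the 13E geometry and the silyl ether unchanged.

**Step 10**
Reactants: 15 C15 alcohol; 16 isobutyryl chloride (2‑methylpropanoyl chloride)
Product: 17 silyl ether ester ((13E)‑17‑(tert‑butyldimethylsilyloxy)labda‑7,13‑dien‑15‑yl 2‑methylpropanoate)
Conditions: pyridine, DMAP (cat.), CH2Cl2, 0 °C
Reagents that add atoms: none
Why: Nucleophilic acyl substitution on the acid chloride esterifies the only free hydroxyl.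

**Step 11**
Reactants: 17 silyl ether ester
Product: 18 hydroxy ester ((13E)‑17‑hydroxylabda‑7,13‑dien‑15‑yl 2‑methylpropanoate)
Conditions: HF·pyridine, THF, 0 °C → rt
Reagents that add atoms: none
Why: Fluoride‑driven desilylation under mildly acidic conditions frees the C17 alcohol without cleaving or migrating the isobutyrate.

**Step 12**
Reactants: 18 hydroxy ester
Product: 19 enal ((13E)‑17‑oxolabda‑7,13‑dien‑15‑yl 2‑methylpropanoate)
Conditions: MnO2, CH2Cl2, rt
Reagents that add atoms: none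
Why: Chemoselective allylic oxidation gives the conjugated aldehyde; C9 is not enolisable through this cross‑conjugated enal.

**Step 13**
Reactants: 19 enal
Product: 20 target, (13E)‑15‑(2‑methylpropanoyloxy)labda‑7,13‑dien‑17‑oic acid
Conditions: NaClO2, NaH2PO4, 2‑methyl‑2‑butene, t‑BuOH/H2O, rt
Reagents that add atoms: sodium chlorite, [Na+].[O-]Cl=O
Why: Pinnick oxidation converts the enal to the acid while the scavenger protects both olefins and the ester is inert.

**Compound list**
1 | (−)‑sclareol, (13R)‑labd‑14‑ene‑8α,13‑diol | C=C[C@](C)(O)CC[C@H]1[C@](C)(O)CC[C@H]2C(C)(C)CCC[C@]12C | starting material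
2 | hydroxy acid, (13R)‑8α,13‑dihydroxy‑15‑norlabdan‑14‑oic acid | OC(=O)[C@](C)(O)CC[C@H]1[C@](C)(O)CC[C@H]2C(C)(C)CCC[C@]12C | intermediate
3 | hydroxy ketone, (8α)‑8‑hydroxy‑14,15‑dinorlabdan‑13‑one | CC(=O)CC[C@H]1[C@](C)(O)CC[C@H]2C(C)(C)CCC[C@]12C | intermediate
4 | chlorosulfite, 13‑oxo‑14,15‑dinorlabdan‑8α‑yl chlorosulfite | CC(=O)CC[C@H]1[C@](C)(OS(=O)Cl)CC[C@H]2C(C)(C)CCC[C@]12C | intermediate
5 | olefin ketone, 14,15‑dinorlabd‑8(17)‑en‑13‑one | CC(=O)CC[C@H]1C(=C)CC[C@H]2C(C)(C)CCC[C@]12C | intermediate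
6 | dimethyl carbonate | COC(=O)OC | starting material
7 | sodium (Z)‑enolate of 8 | [Na+].COC(=O)/C=C(\[O-])CC[C@H]1C(=C)CC[C@H]2C(C)(C)CCC[C@]12C | intermediate
8 | β‑keto ester, methyl 13‑oxo‑16‑norlabd‑8(17)‑en‑15‑oate | COC(=O)CC(=O)CC[C@H]1C(=C)CC[C@H]2C(C)(C)CCC[C@]12C | intermediate
9 | lithium (Z)‑enolate of 8 | [Li+].COC(=O)/C=C(\[O-])CC[C@H]1C(=C)CC[C@H]2C(C)(C)CCC[C@]12C | intermediate
10 | enol phosphate, methyl (13Z)‑13‑(diethoxyphosphoryloxy)‑16‑norlabda‑8(17),13‑dien‑15‑oate | COC(=O)/C=C(\OP(=O)(OCC)OCC)CC[C@H]1C(=C)CC[C@H]2C(C)(C)CCC[C@]12C | intermediate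
11 | methyl copalate, methyl (13E)‑labda‑8(17),13‑dien‑15‑oate | COC(=O)/C=C(\C)CC[C@H]1C(=C)CC[C@H]2C(C)(C)CCC[C@]12C | intermediate
12 | epoxide, methyl (13E)‑8α,17‑epoxylabd‑13‑en‑15‑oate | COC(=O)/C=C(\C)CC[C@H]1[C@@]2(CO2)CC[C@H]3C(C)(C)CCC[C@]13C | intermediate
13 | allylic alcohol, methyl (13E)‑17‑hydroxylabda‑7,13‑dien‑15‑oate | COC(=O)/C=C(\C)CC[C@H]1C(CO)=CC[C@H]2C(C)(C)CCC[C@]12C | intermediate
14 | silyl ether, methyl (13E)‑17‑(tert‑butyldimethylsilyloxy)labda‑7,13‑dien‑15‑oate | COC(=O)/C=C(\C)CC[C@H]1C(CO[Si](C)(C)C(C)(C)C)=CC[C@H]2C(C)(C)CCC[C@]12C | intermediate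
15 | C15 alcohol, (13E)‑17‑(tert‑butyldimethylsilyloxy)labda‑7,13‑dien‑15‑ol | OC/C=C(\C)CC[C@H]1C(CO[Si](C)(C)C(C)(C)C)=CC[C@H]2C(C)(C)CCC[C@]12C | intermediate
16 | isobutyryl chloride | CC(C)C(=O)Cl | starting material
17 | silyl ether ester, (13E)‑17‑(tert‑butyldimethylsilyloxy)labda‑7,13‑dien‑15‑yl 2‑methylpropanoate | CC(C)C(=O)OC/C=C(\C)CC[C@H]1C(CO[Si](C)(C)C(C)(C)C)=CC[C@H]2C(C)(C)CCC[C@]12C | intermediate
18 | hydroxy ester, (13E)‑17‑hydroxylabda‑7,13‑dien‑15‑yl 2‑methylpropanoate | CC(C)C(=O)OC/C=C(\C)CC[C@H]1C(CO)=CC[C@H]2C(C)(C)CCC[C@]12C | intermediate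
19 | enal, (13E)‑17‑oxolabda‑7,13‑dien‑15‑yl 2‑methylpropanoate | CC(C)C(=O)OC/C=C(\C)CC[C@H]1C(C=O)=CC[C@H]2C(C)(C)CCC[C@]12C | intermediate
20 | (13E)‑15‑(2‑methylpropanoyloxy)labda‑7,13‑dien‑17‑oic acid | C/C(=C\COC(=O)C(C)C)CC[C@H]1C(C(=O)O)=CC[C@H]2C(C)(C)CCC[C@]12C | target

**Totals**
Total step count: 13. Longest linear sequence: 13 steps, from sclareol 1 to 20.

**Three steps most likely to fail**

Step 7 (epoxide to allylic alcohol). Risks are loss of the C9 hydrogen giving the Δ8 olefin, hydride shift to a saturated aldehyde, and partial exchange of the methyl ester for the isopropyl ester. The last is harmless because step 9 reduces either ester to 15. The fallback sets out from 11 and comes back at 13. The exocyclic olefin of 11 is ozonised selectively in the presence of the electron‑poor enoate (O3, CH2Cl2/pyridine, −78 °C; Me2S) to give methyl (13E)‑8‑oxo‑17‑norlabd‑13‑en‑15‑oate F6. Kinetic enolisation away from the hindered C9 (KN(SiMe3)2, THF, −78 °C; PhNTf2) gives methyl (13E)‑8‑(trifluoromethylsulfonyloxy)‑17‑norlabda‑7,13‑dien‑15‑oate F7. Stille hydroxymethylation (Bu3SnCH2OH, Pd(PPh3)4, LiCl, dioxane, 100 °C) then gives 13 with the Δ7 position fixed by the triflate.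

Step 2 (regiochemistry of the dehydration; acid could also close 3 to the cyclic enol ether). The fallback sets out from 3 and comes back at 13, and switches ring B to the endocyclic series so that the exocyclic olefin is no longer needed. The Δ7 isomer that accompanies 5 (favoured when the elimination is run warm or as a thermal syn‑elimination), 14,15‑dinorlabd‑7‑en‑13‑one F1, is isolated on AgNO3‑impregnated silica. It is taken through the conditions of steps 3, 4 and 5 to give in turn methyl 13‑oxo‑16‑norlabd‑7‑en‑15‑oate F2, methyl (13Z)‑13‑(diethoxyphosphoryloxy)‑16‑norlabda‑7,13‑dien‑15‑oate F3 and methyl (13E)‑labda‑7,13‑dien‑15‑oate F4. Allylic hydroxylation of the C17 methyl group of F4 (SeO2 cat., t‑BuOOH, CH2Cl2, rt) gives 13 directly, so steps 6 and 7 are skipped.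

Step 5 (cuprate coupling; loss of geometry on warming, incomplete conversion, or an enol phosphate of insufficient Z purity carried in from step 4). The fallback sets out from 8 and comes back at 11, so it bypasses the enol phosphate altogether. Compound 8 is triflated under lithium chelation control (Tf2O, aq. LiOH, toluene, 5 °C) to methyl (13Z)‑13‑(trifluoromethylsulfonyloxy)‑16‑norlabda‑8(17),13‑dien‑15‑oate F5. This is cross‑coupled with MeMgBr under Fe(acac)3 catalysis (THF/NMP, −30 °C) with retention of geometry to give 11.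

**Further compounds**
F1 | step 2 | 14,15‑dinorlabd‑7‑en‑13‑one | CC(=O)CC[C@H]1C(C)=CC[C@H]2C(C)(C)CCC[C@]12C
F2 | step 2 | methyl 13‑oxo‑16‑norlabd‑7‑en‑15‑oate | COC(=O)CC(=O)CC[C@H]1C(C)=CC[C@H]2C(C)(C)CCC[C@]12C
F3 | step 2 | methyl (13Z)‑13‑(diethoxyphosphoryloxy)‑16‑norlabda‑7,13‑dien‑15‑oate | COC(=O)/C=C(\OP(=O)(OCC)OCC)CC[C@H]1C(C)=CC[C@H]2C(C)(C)CCC[C@]12C
F4 | step 2 | methyl (13E)‑labda‑7,13‑dien‑15‑oate | COC(=O)/C=C(\C)CC[C@H]1C(C)=CC[C@H]2C(C)(C)CCC[C@]12C
F5 | step 5 | methyl (13Z)‑13‑(trifluoromethylsulfonyloxy)‑16‑norlabda‑8(17),13‑dien‑15‑oate | COC(=O)/C=C(\OS(=O)(=O)C(F)(F)F)CC[C@H]1C(=C)CC[C@H]2C(C)(C)CCC[C@]12C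
F6 | step 7 | methyl (13E)‑8‑oxo‑17‑norlabd‑13‑en‑15‑oate | COC(=O)/C=C(\C)CC[C@H]1C(=O)CC[C@H]2C(C)(C)CCC[C@]12C
F7 | step 7 | methyl (13E)‑8‑(trifluoromethylsulfonyloxy)‑17‑norlabda‑7,13‑dien‑15‑oate | COC(=O)/C=C(\C)CC[C@H]1C(OS(=O)(=O)C(F)(F)F)=CC[C@H]2C(C)(C)CCC[C@]12C
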